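Product cannot be made at the start of either flask: its step feeds on intermediate B, and none is charged.

| flask | substrate | temperature | time |
|---|---|---|---|
| Saturday's | 32 mM | 25 °C | 50 min |
| Friday's | 32 mM | 33 °C | 50 min |

    substrate → intermediate A (k1 = 0.075 min⁻¹, Ea1 = 94.0 kJ mol⁻¹)
    intermediate A → intermediate B (k2 = 0.14 min⁻¹, Ea2 = 79.0 kJ mol⁻¹)
    intermediate B → product (k3 = 0.011 min⁻¹, Ea3 = 89.0 kJ mol⁻¹)
    (constants at 25 °C)

- the constants hold at 25 °C; other temperatures follow from the activation energies

1. which of these there is most of at the end, counted by the substrate in it, Saturday's (intermediate B / substrate / product / intermediate A)
2. which of these there is most of at the end, counted by the substrate in it, Friday's (intermediate B / substrate / product / intermediate A)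
3. amount of the one of these that there is most of at the end, in percent of the substrate charged, Saturday's
4. amount of the one of these that there is most of at the end, in percent of the substrate charged, Friday's

We reckon by rates. With the whole charge in intermediate B from the first minute, the last step of Saturday's flask would start at 0.352 mM min⁻¹. Two things slow it. The first is arrival: material spends on average the reciprocal of each rate constant in the first two steps, so the last step runs about 20.5 min late. This shortcut needs the last step, the rate-limiting step, to be slower than both others. The second is draining: as a simplification, we let the whole charge reach intermediate B at the end of that lag, and in this reckoning the rate then falls by the same proportion each minute.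

We call the accumulated slowing the unfinished share: the exponential of minus the last step's rate constant times the time left after the lag, which we take as our estimate of the part of the charge not yet product. At 33 °C the constants become 0.202 min⁻¹, 0.322 min⁻¹ and 0.0281 min⁻¹, so Friday's unfinished share is 30.8%. Saturday's is 72.3%.

Friday's flask should therefore end mostly as product, at 69.2%, which is more than what is unfinished. On Saturday the first step's rate has fallen by a factor of 0.0235, and taking what still stands upstream from the unfinished share leaves intermediate B at 67.2%.

The forecast says “material piles up in intermediate B” and gives intermediate B at 67.5% for Saturday's flask and product at 68.8% for Friday's, close to our figures but not the same.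

The simulation gives intermediate B at 67.6% on Saturday and product at 68.8% on Friday, so the forecast held.

Neither flask is at rest at 50 min. Friday's c(intermediate B) still stands at 31.2% of the charge, while upstream there is 0% substrate and 0.00690% intermediate A, so in Friday's flask the material upstream is far less than intermediate B. Carried on to 500 min, Saturday's unfinished share shrinks to 0.512%, and the run shows 0.520% intermediate B beside 99.5% product. Friday's shrinks to <0.001%, with product at >99.9%. Ten times the time adds 72 percentage points of product in Saturday's flask.

Now take Friday's flask left until 2.0 h. The unfinished share, carried on from 30.8%, becomes 4.30%, which promises product at 95.7%. The simulation gives 95.6%, with 4.36% intermediate B.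

Its constants were drawn at random within sensible limits; the result is computed.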